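**Retrosynthetic overview**
1. Ring B (the γ-lactone) is made last. Its C16(=O)–O unit is carbon dioxide, inserted in one flask between C15 (C15–C16, carboxylation of a C15 alkenylboronate) and C2 (O–C2, palladium π-allyl closure).
2. Enabling feature: C15 is an sp2 carbon (exocyclic C15=C17) bound directly to C1, and C2 is both the lactone carbinol carbon and allylic to the C3=C4 olefin of ring A. C15–C1–C2 can therefore act as a vinyl-anion/allyl-cation pair that adds across one C=O of CO2.
3. Ring A (the 14-membered carbocycle) is closed at C1–C2 by a copper-catalysed borylative cyclisation of a C15 allene onto the C2 enal, which also installs the C15 boron and C2 oxygen handles.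
4. The allene comes from a terminal alkyne (Crabbé homologation), the alkyne from catalyst-controlled propargylation of the C13 epoxy aldehyde, the oxirane from a Sharpless epoxidation, and C2–C13 with both (E)-olefins from (2E,6E)-farnesol.
5. Order of ring formation: oxirane (step 3), ring A (step 10), ring B (step 12).

Key step: step 12

Assumption: cembrane numbering is used (C1 ring-fusion CH, C2 lactone carbinol, C13 acetoxy carbon, C15 alkene carbon on C1, C16 lactone carbonyl, C17 exocyclic CH2), and the copper-mediated ring closure of step 10 is taken to be 1,2-syn, by analogy with (Z)-allylmetal additions; steps 11 and 12 are built on that.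

**Step 1**
Reactants: 1 (2E,6E)-farnesol
Product: 2 farnesyl tert-butyldimethylsilyl ether
Conditions: TBSCl, imidazole, DMF, 0 °C to rt
Reagents that add atoms: tert-butyldimethylsilyl chloride, CC(C)(C)[Si](C)(C)Cl
Why: Standard silylation of the primary allylic alcohol masks the future C2 oxygen, so that only the hydroxyl made in step 2 can direct the epoxidation; no stereocenter is formed.

**Step 2**
Reactants: 2 farnesyl tert-butyldimethylsilyl ether
Product: 3 (2E,6E,10E)-12-silyloxy-2,6,10-trimethyldodeca-2,6,10-trien-1-ol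
Conditions: SeO2 (cat.), t-BuOOH, salicylic acid (cat.), CH2Cl2, 0 °C to rt
Reagents that add atoms: tert-butyl hydroperoxide, CC(C)(C)OO; selenium dioxide (catalytic oxygen carrier), O=[Se]=O
Why: Riley-type allylic oxidation (ene reaction, then [2,3]-shift) should attack the most electron-rich terminal gem-dimethyl olefin at its (E)-methyl group and give the (E)-allylic alcohol, leaving the other two trisubstituted olefins alone.

**Step 3**
Reactants: 3 (2E,6E,10E)-12-silyloxy-2,6,10-trimethyldodeca-2,6,10-trien-1-ol
Product: 4 (2R,3R)-epoxy alcohol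
Conditions: Ti(OiPr)4 (cat.), D-(−)-diethyl tartrate (cat.), t-BuOOH, 4 Å MS, CH2Cl2, −20 °C
Reagents that add atoms: tert-butyl hydroperoxide, CC(C)(C)OO
Why: Sharpless asymmetric epoxidation is directed by the free primary allylic hydroxyl, so only the C11=C12 olefin reacts, and the D-(−)-tartrate should deliver oxygen to the face that gives the (2R,3R)-epoxy alcohol, which is the 11R,12S oxirane of the target.

**Step 4**
Reactants: 4 (2R,3R)-epoxy alcohol
Product: 5 (2S,3R)-epoxy aldehyde
Conditions: 2,2,6,6-tetramethylpiperidin-1-oxyl (cat.), PhI(OAc)2, CH2Cl2, rt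
Reagents that add atoms: none
Why: The nitroxyl-catalysed oxidation stops at the aldehyde under near-neutral conditions that spare oxirane, silyl ether and olefins, and the quaternary α-carbon cannot epimerise.

**Step 5**
Reactants: 5 (2S,3R)-epoxy aldehyde
Product: 7 (1S)-homopropargylic alcohol, via O-pinacolboryl ether 6 (not isolated)
Conditions: allenylboronic acid pinacol ester, 3,3'-bis(2,4,6-triisopropylphenyl)-1,1'-binaphthyl-2,2'-diyl hydrogen phosphate (cat., the antipode that directs addition to the Si face), 4 Å MS, toluene, −30 °C; aq. NaHCO3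
Reagents that add atoms: allenylboronic acid pinacol ester, C=C=CB1OC(C)(C)C(C)(C)O1
Why: Chiral-phosphoric-acid-catalysed propargylation with an allenylboronate runs by SE2' through a six-membered cyclic transition state, and Si-face addition sets C13 (S) under catalyst control, the α-quaternary epoxy aldehyde having only a weak bias of its own.

**Step 6**
Reactants: 7 (1S)-homopropargylic alcohol
Product: 8 (1S)-homopropargylic acetate
Conditions: Ac2O, 4-(dimethylamino)pyridine (cat.), pyridine, CH2Cl2, 0 °C to rt
Reagents that add atoms: acetic anhydride, CC(=O)OC(C)=O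
Why: Nucleophile-catalysed acylation installs the C13 acetate of the target early and also blocks Payne rearrangement of the epoxy alcohol in the basic steps that follow.

**Step 7**
Reactants: 8 (1S)-homopropargylic acetate
Product: 10 terminal allene, via Mannich base 9 (not isolated)
Conditions: (CH2O)n, CuI, Cy2NH, 1,4-dioxane, 100 °C
Reagents that add atoms: paraformaldehyde (formaldehyde), C=O
Why: Crabbé homologation (Mannich reaction to the propargylic amine, then copper-mediated 1,5-hydride transfer and elimination of the imine) turns the terminal alkyne into the terminal allene and adds C17 without touching a stereocenter.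

**Step 8**
Reactants: 10 terminal allene
Product: 11 allenyl allylic alcohol
Conditions: TBAF, AcOH, THF, 0 °C to rt
Reagents that add atoms: none
Why: Acetic-acid-buffered fluoride should cleave the primary allylic silyl ether without acetate migration or oxirane opening.

**Step 9**
Reactants: 11 allenyl allylic alcohol
Product: 12 allenyl (E)-enal
Conditions: 2,2,6,6-tetramethylpiperidin-1-oxyl (cat.), PhI(OAc)2, CH2Cl2, rt
Reagents that add atoms: none
Why: The same mild nitroxyl-catalysed oxidation converts the primary allylic alcohol into the (E)-enal without isomerising the trisubstituted olefin or attacking the allene.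

**Step 10**
Reactants: 12 allenyl (E)-enal
Product: 14 macrocyclic 1,2-syn hydroxy alkenylboronate, via O-pinacolboryl ether 13 (not isolated)
Conditions: B2pin2, CuCl (cat.), 1,2-bis(2,5-diphenylphospholano)ethane (cat., the antipode matched to 1R), NaOtBu (cat.), THF, rt, slow addition of 12 to 1 mM; aq. NH4Cl
Reagents that add atoms: bis(pinacolato)diboron, CC1(C)OB(OC1(C)C)B1OC(C)(C)C(C)(C)O1
Why: Proposed new method: the ligand-bound Cu–Bpin species (from CuCl, NaOtBu and B2pin2) should add syn across the terminal C15=C17 bond of the allene with boron on the central carbon C15, giving a (Z)-2-boryl allylcopper that attacks the C2 aldehyde through C1 in a six-membered chair (hence 1,2-syn), the chiral ligand choosing the aldehyde face and so the 1R,2S configuration, after which B2pin2 frees copper from the alkoxide; the closest known reaction is the intermolecular copper-catalysed coupling of monosubstituted allenes, B2pin2 and aldehydes to 2-boryl homoallylic alcohols, and closure at C1–C2 by allylmetal addition to a C2 aldehyde is the established cembranoid macrocyclisation with allylchromium reagents; new here is the 14-membered ring closure, which needs high dilution and Cu–B addition to the allene in preference to the enal.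

**Step 11**
Reactants: 14 macrocyclic 1,2-syn hydroxy alkenylboronate
Product: 15 macrocyclic 1,2-anti allylic benzoate
Conditions: PhCO2H, PPh3, DIAD, toluene, −20 °C to rt
Reagents that add atoms: benzoic acid, OC(=O)c1ccccc1
Why: In the Mitsunobu esterification benzoate displaces the C2 alkoxyphosphonium ion by SN2, which inverts C2 to the 1,2-anti arrangement of the target and installs the allylic leaving group for the key step in the same operation.

**Step 12**
Reactants: 15 macrocyclic 1,2-anti allylic benzoate
Product: 17 target lactone, via cesium carboxylate 16 (not isolated)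
Conditions: chloro[1,3-bis(2,6-diisopropylphenyl)imidazol-2-ylidene]copper, (IPr)CuCl (cat.), CsF, CO2 (1 atm), DMF, 70 °C; then Pd(PPh3)4 (cat.), 40 °C
Reagents that add atoms: carbon dioxide, O=C=O
Why: Fluoride-assisted boron-to-copper transmetalation of the 1,1-disubstituted alkenylboronate gives a copper alkenyl that inserts CO2 into its Cu–C15 bond (C15–C16 formed) and releases cesium carboxylate 16; Pd(PPh3)4 then ionises the allylic C2 benzoate with inversion to an η3-allyl complex over C2–C3–C4, and the tethered carboxylate attacks C2 anti to palladium (O–C2 formed). The closest known reaction types are the copper-catalysed carboxylation of alkenylboronic esters with CO2 and the Tsuji–Trost cyclisation of carboxylates onto allylic esters to γ-vinyl-γ-butyrolactones. Ring B closes in a 5-exo mode on the allyl terminus C2 with the C3=C4 unit left exocyclic; attack at C4 would need a seven-membered ring, a quaternary C–O bond and an anti-placed C1, so it is disfavoured. The only new stereocenter, C2, is set by double inversion (net retention) at the benzoate carbon of 15, which gives the trans ring fusion (1R,2S); the (E)-C3=C4 geometry is kept because C1 sits syn on the allyl unit, its anti position clashing with the C4 methyl. The step needs carboxylation to win over alkenyl–allyl coupling, which is secured by adding the zerovalent palladium catalyst only after CO2 uptake is complete and by the strain of any direct C15–C2 or C15–C4 bond. Acetate, oxirane and the remote C7=C8 olefin are inert to both catalysts.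

**Compound list**
1 | (2E,6E)-farnesol, (2E,6E)-3,7,11-trimethyldodeca-2,6,10-trien-1-ol | OC/C=C(\C)CC/C=C(\C)CCC=C(C)C | starting material
2 | tert-butyl(dimethyl){[(2E,6E)-3,7,11-trimethyldodeca-2,6,10-trien-1-yl]oxy}silane | CC(C)(C)[Si](C)(C)OC/C=C(\C)CC/C=C(\C)CCC=C(C)C | intermediate
3 | (2E,6E,10E)-12-[(tert-butyldimethylsilyl)oxy]-2,6,10-trimethyldodeca-2,6,10-trien-1-ol | CC(C)(C)[Si](C)(C)OC/C=C(\C)CC/C=C(\C)CC/C=C(\C)CO | intermediate
4 | [(2R,3R)-3-{(3E,7E)-9-[(tert-butyldimethylsilyl)oxy]-3,7-dimethylnona-3,7-dien-1-yl}-2-methyloxiran-2-yl]methanol | CC(C)(C)[Si](C)(C)OC/C=C(\C)CC/C=C(\C)CC[C@H]1O[C@]1(C)CO | intermediate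
5 | (2S,3R)-3-{(3E,7E)-9-[(tert-butyldimethylsilyl)oxy]-3,7-dimethylnona-3,7-dien-1-yl}-2-methyloxirane-2-carbaldehyde | CC(C)(C)[Si](C)(C)OC/C=C(\C)CC/C=C(\C)CC[C@H]1O[C@]1(C)C=O | intermediate
6 | O-pinacolboryl ether of 7 (boron on the C13 oxygen) | CC(C)(C)[Si](C)(C)OC/C=C(\C)CC/C=C(\C)CC[C@H]1O[C@]1(C)[C@@H](OB2OC(C)(C)C(C)(C)O2)CC#C | intermediate
7 | (1S)-1-[(2R,3R)-3-{(3E,7E)-9-[(tert-butyldimethylsilyl)oxy]-3,7-dimethylnona-3,7-dien-1-yl}-2-methyloxiran-2-yl]but-3-yn-1-ol | CC(C)(C)[Si](C)(C)OC/C=C(\C)CC/C=C(\C)CC[C@H]1O[C@]1(C)[C@@H](O)CC#C | intermediate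
8 | (1S)-1-[(2S,3R)-3-{(3E,7E)-9-[(tert-butyldimethylsilyl)oxy]-3,7-dimethylnona-3,7-dien-1-yl}-2-methyloxiran-2-yl]but-3-yn-1-yl acetate | CC(C)(C)[Si](C)(C)OC/C=C(\C)CC/C=C(\C)CC[C@H]1O[C@]1(C)[C@@H](OC(C)=O)CC#C | intermediate
9 | (1S)-5-(dicyclohexylamino)-1-[(2S,3R)-3-{(3E,7E)-9-[(tert-butyldimethylsilyl)oxy]-3,7-dimethylnona-3,7-dien-1-yl}-2-methyloxiran-2-yl]pent-3-yn-1-yl acetate | CC(C)(C)[Si](C)(C)OC/C=C(\C)CC/C=C(\C)CC[C@H]1O[C@]1(C)[C@@H](OC(C)=O)CC#CCN(C2CCCCC2)C2CCCCC2 | intermediate
10 | (1S)-1-[(2S,3R)-3-{(3E,7E)-9-[(tert-butyldimethylsilyl)oxy]-3,7-dimethylnona-3,7-dien-1-yl}-2-methyloxiran-2-yl]penta-3,4-dien-1-yl acetate | CC(C)(C)[Si](C)(C)OC/C=C(\C)CC/C=C(\C)CC[C@H]1O[C@]1(C)[C@@H](OC(C)=O)CC=C=C | intermediate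
11 | (1S)-1-[(2S,3R)-3-[(3E,7E)-9-hydroxy-3,7-dimethylnona-3,7-dien-1-yl]-2-methyloxiran-2-yl]penta-3,4-dien-1-yl acetate | OC/C=C(\C)CC/C=C(\C)CC[C@H]1O[C@]1(C)[C@@H](OC(C)=O)CC=C=C | intermediate
12 | (1S)-1-[(2S,3R)-3-[(3E,7E)-3,7-dimethyl-9-oxonona-3,7-dien-1-yl]-2-methyloxiran-2-yl]penta-3,4-dien-1-yl acetate | O=C/C=C(\C)CC/C=C(\C)CC[C@H]1O[C@]1(C)[C@@H](OC(C)=O)CC=C=C | intermediate
13 | 2-O-pinacolboryl ether of 14 | C=C(B1OC(C)(C)C(C)(C)O1)[C@@H]2[C@H](OB4OC(C)(C)C(C)(C)O4)/C=C(\C)CC/C=C(\C)CC[C@H]3O[C@]3(C)[C@@H](OC(C)=O)C2 | intermediate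
14 | (1R,2S,3E,7E,11R,12S,13S)-13-acetoxy-11,12-epoxy-15-(4,4,5,5-tetramethyl-1,3,2-dioxaborolan-2-yl)-16-norcembra-3,7,15(17)-trien-2-ol (1,2-syn; C2 oxygen on the face opposite to that of the target) | C=C(B1OC(C)(C)C(C)(C)O1)[C@@H]2[C@H](O)/C=C(\C)CC/C=C(\C)CC[C@H]3O[C@]3(C)[C@@H](OC(C)=O)C2 | intermediate
15 | (1R,2R,3E,7E,11R,12S,13S)-13-acetoxy-11,12-epoxy-15-(4,4,5,5-tetramethyl-1,3,2-dioxaborolan-2-yl)-16-norcembra-3,7,15(17)-trien-2-yl benzoate (1,2-anti; C2 oxygen placed as in the target) | C=C(B1OC(C)(C)C(C)(C)O1)[C@@H]2[C@@H](OC(=O)c4ccccc4)/C=C(\C)CC/C=C(\C)CC[C@H]3O[C@]3(C)[C@@H](OC(C)=O)C2 | intermediate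
16 | cesium (1R,2S,3E,7E,11R,12S,13S)-13-acetoxy-2-(benzoyloxy)-11,12-epoxycembra-3,7,15(17)-trien-16-oate | [Cs+].[O-]C(=O)C(=C)[C@@H]2[C@@H](OC(=O)c4ccccc4)/C=C(\C)CC/C=C(\C)CC[C@H]3O[C@]3(C)[C@@H](OC(C)=O)C2 | intermediate
17 | (1R,2S,3E,7E,11R,12S,13S)-13-acetoxy-11,12-epoxycembra-3,7,15(17)-trien-16,2-olide | C=C1C(=O)O[C@H]2/C=C(\C)CC/C=C(\C)CC[C@H]3O[C@]3(C)[C@@H](OC(C)=O)C[C@H]12 | target

Total step count: 12. Longest linear sequence: 12 (fully linear from farnesol).

**Steps most likely to fail**

Step 10 (Proposed new method). The ring closure may lose to intermolecular oligomerisation, the Cu–B species may add to the enal instead of the allene, and the ligand may control the aldehyde face poorly against the existing C13 center. The fallback uses known reaction types, sets out from 12 and comes back at 14. Platinum-catalysed diboration of the terminal C15=C17 bond of the allene (B2pin2, Pt(dba)2, PCy3, toluene, 50 °C) should give the (Z)-allyl/alkenyl bis(boronate) F1. Warming F1 at high dilution with a chiral phosphoric acid should close ring A by intramolecular allylboration through the chair transition state, giving 13 and, after hydrolytic work-up, 14. Boron is thus placed before the ring closure and the closure itself needs no metal.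

Step 12. Protodeboronation may compete with CO2 insertion; the allylic benzoate may ionise thermally and scramble C2 before palladium is added; the product, itself an allylic ester, may be re-ionised and eliminate to a diene. The fallback sets out from 14 and comes back at 17. The free alcohol 14 is carboxylated under the same copper/CsF/CO2 conditions to the cesium hydroxy carboxylate F2. Work-up with cold pH 5 phosphate buffer (no strong acid, to avoid lactonisation with retention) gives the hydroxy acid F3. Intramolecular Mitsunobu lactonisation (PPh3, DIAD, THF, 0 °C) then forms O–C2 by SN2 with inversion and gives 17, so the inversion and the ring closure are merged and no palladium is used.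

Step 11. Elimination to the diene, SN2' transposition to C4, or esterification with retention through an acyloxyphosphonium ion may compete at this hindered allylic carbinol. The fallback sets out from 14 and comes back at 15. Dess–Martin oxidation (NaHCO3, CH2Cl2) gives the ketone F4. Corey–Bakshi–Shibata reduction ((S)- or (R)-2-methyl-CBS-oxazaborolidine, catecholborane, −78 °C) should give the 1,2-anti alcohol F5 under reagent control. Benzoylation with retention (BzCl, pyridine, 4-(dimethylamino)pyridine) gives 15. The same direct benzoylation would be used if step 10 turned out to give the anti alcohol.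

**Further compounds**
F1 | step 10 | (1S,3Z)-1-[(2S,3R)-3-[(3E,7E)-3,7-dimethyl-9-oxonona-3,7-dien-1-yl]-2-methyloxiran-2-yl]-4,5-bis(4,4,5,5-tetramethyl-1,3,2-dioxaborolan-2-yl)pent-3-en-1-yl acetate | O=C/C=C(\C)CC/C=C(\C)CC[C@H]1O[C@]1(C)[C@@H](OC(C)=O)C/C=C(/B2OC(C)(C)C(C)(C)O2)CB3OC(C)(C)C(C)(C)O3
F2 | step 12 | cesium (1R,2R,3E,7E,11R,12S,13S)-13-acetoxy-11,12-epoxy-2-hydroxycembra-3,7,15(17)-trien-16-oate (1,2-syn) | [Cs+].[O-]C(=O)C(=C)[C@@H]2[C@H](O)/C=C(\C)CC/C=C(\C)CC[C@H]3O[C@]3(C)[C@@H](OC(C)=O)C2
F3 | step 12 | (1R,2R,3E,7E,11R,12S,13S)-13-acetoxy-11,12-epoxy-2-hydroxycembra-3,7,15(17)-trien-16-oic acid (1,2-syn) | OC(=O)C(=C)[C@@H]2[C@H](O)/C=C(\C)CC/C=C(\C)CC[C@H]3O[C@]3(C)[C@@H](OC(C)=O)C2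
F4 | step 11 | (1R,3E,7E,11R,12S,13S)-13-acetoxy-11,12-epoxy-15-(4,4,5,5-tetramethyl-1,3,2-dioxaborolan-2-yl)-16-norcembra-3,7,15(17)-trien-2-one | C=C(B1OC(C)(C)C(C)(C)O1)[C@@H]2C(=O)/C=C(\C)CC/C=C(\C)CC[C@H]3O[C@]3(C)[C@@H](OC(C)=O)C2
F5 | step 11 | (1R,2R,3E,7E,11R,12S,13S)-13-acetoxy-11,12-epoxy-15-(4,4,5,5-tetramethyl-1,3,2-dioxaborolan-2-yl)-16-norcembra-3,7,15(17)-trien-2-ol (1,2-anti; C2 epimer of 14) | C=C(B1OC(C)(C)C(C)(C)O1)[C@@H]2[C@@H](O)/C=C(\C)CC/C=C(\C)CC[C@H]3O[C@]3(C)[C@@H](OC(C)=O)C2
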